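**Retrosynthetic overview**

1. The last operation is hydrogenolysis of seven benzyl groups. Before it, the ester C–O bond to the side chain is made by Mitsunobu inversion of tribenzylated natural (R)-danshensu with a cyclobutane monoacid, which gives the (S)-configured lactate carbon of the target.
2. The cyclobutane is closed by forming the C–C bond between the ring carbon that carries the ester carbonyl and the ring carbon that carries the 3,4-dioxygenated phenyl ring. A pyrrolidine with its nitrogen between exactly these two carbons is contracted by loss of N2 (iodonitrene, 1,1-diazene, 1,4-biradical) with retention.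
3. Enabling feature: around the four-membered ring, carboxyl and aryl groups alternate (C–CO2R, C–Ar, C–CO2H, C–Ar′). This is the 2-carboxy-3-aryl-4-carboxy-5-aryl pattern of an azomethine ylide/cinnamate cycloadduct, and the two carbons to be joined are α to an ester and benzylic, so both radical ends are stabilised.
4. The core is the monoester of an all-trans meso diacid (all four substituents pseudo-equatorial, the thermodynamic minimum). The temporary ring nitrogen makes the two carboxyl groups different (tert-butyl versus benzyl ester), the absolute configuration rests on the two aryl-bearing carbons set in a catalytic exo-selective [3+2] step, and the one misplaced ester carbon is corrected afterwards by thermodynamic epimerisation.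
5. Ring order: pyrrolidine (step 3, from glycine tert-butyl ester, 3,4-bis(benzyloxy)benzaldehyde and benzyl 4-benzyloxycinnamate), then cyclobutane (step 4).

Key step: step 4

Remark (assumption): (S)-DTBM-Segphos on monovalent copper is assumed to give the (2S,3S,4R,5R) exo cycloadduct in step 3; should the sense of induction be opposite, the (R)-ligand is used and nothing else changes.

**Route**

Step 1
Reactants: 1 (E)-4-hydroxycinnamic acid (p-coumaric acid)
Product: 2 benzyl (E)-3-[4-(benzyloxy)phenyl]prop-2-enoate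
Conditions: BnBr (2.3 equiv), K2CO3 (2.5 equiv), DMF, 60 °C
Reagents that add atoms: benzyl bromide, BrCc1ccccc1
Why: Williamson etherification and carboxylate O-alkylation (SN2 on benzyl bromide) cap both acidic OH groups at once while the E-alkene is untouched, and no stereocentre is formed.

Step 2
Reactants: 3 3,4-bis(benzyloxy)benzaldehyde; 4 glycine tert-butyl ester hydrochloride
Product: 5 tert-butyl N-[(E)-3,4-bis(benzyloxy)benzylidene]glycinate
Conditions: Et3N (1.1 equiv), MgSO4, CH2Cl2, rt; crude imine used directly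
Reagents that add atoms: none
Why: Condensation of the liberated amino ester with the aldehyde (imine formation, water bound by MgSO4) should give the E-aldimine that serves as the azomethine ylide precursor, and no stereocentre is formed.

Step 3
Reactants: 5 tert-butyl N-[(E)-3,4-bis(benzyloxy)benzylidene]glycinate; 2 benzyl (E)-3-[4-(benzyloxy)phenyl]prop-2-enoate
Product: 7 4-benzyl 2-tert-butyl (2S,3S,4R,5R)-5-[3,4-bis(benzyloxy)phenyl]-3-[4-(benzyloxy)phenyl]pyrrolidine-2,4-dicarboxylate, via copper azomethine ylide 6 (not isolated)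
Conditions: Cu(CH3CN)4PF6 (5 mol %), (S)-DTBM-Segphos (5.5 mol %), Et3N (10 mol %), THF, −20 °C to rt
Reagents that add atoms: none
Why: In this catalytic asymmetric 1,3-dipolar cycloaddition the syn (W-shaped) N,O-chelated ylide 6 fixes 2,5-cis, the E-alkene fixes 3,4-trans, the ylide carbon α to the ester bonds to the β-carbon of the cinnamate, and the bulky bisphosphine on monovalent copper should steer the benzyl ester away from the metal (exo: 4-ester trans to the 5-aryl group, 3-aryl cis to the 2-ester) and select the ylide face, so that all four stereocentres arise under catalyst control.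

Step 4
Reactants: 7 4-benzyl 2-tert-butyl (2S,3S,4R,5R)-5-[3,4-bis(benzyloxy)phenyl]-3-[4-(benzyloxy)phenyl]pyrrolidine-2,4-dicarboxylate
Product: 10 1-benzyl 3-tert-butyl (1R,2R,3R,4S)-2-[4-(benzyloxy)phenyl]-4-[3,4-bis(benzyloxy)phenyl]cyclobutane-1,3-dicarboxylate, via isodiazene 8 (not isolated), via 1,4-biradical 9 (not isolated)
Conditions: PhI(OH)OTs (2.5 equiv), NH2CO2NH4 (8 equiv), CF3CH2OH, 80 °C
Reagents that add atoms: none
Why: PhI(OH)OTs and ammonia released from NH2CO2NH4 form an iodonitrene that transfers nitrogen to the ring nitrogen of 7; with a second equivalent of oxidant this gives the 1,1-diazene 8, which loses N2 at 80 °C to the singlet 1,4-biradical 9. The closest known reaction type is the iodonitrene-mediated contraction of 2-ester-5-aryl pyrrolidines to cyclobutanes (nitrogen deletion through an isodiazene). The cyclobutane closes by radical–radical recombination of the two former α-carbons of nitrogen, C2 (stabilised by the tert-butyl ester) and C5 (benzylic), a four-membered ring closure that is faster than rotation about the C2–C3 and C4–C5 bonds. Both re-formed stereocentres are therefore controlled by the memory of the pyrrolidine (retention): the 2,5-cis relationship of 7 becomes the cis relationship of ester and aryl group across the new bond, while C3 and C4 are never touched. The step needs cyclisation to beat β-scission of 9 into two cinnamates and nitrogen transfer to beat oxidation of the arenes; the cisoid geometry in which the ring delivers the two radical centres, and the capping of all phenols as benzyl ethers, should secure this. In one operation the step should give the complete, enantioenriched head-to-tail cyclobutane with two different aryl groups and two differentiated carboxyl groups.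

Step 5
Reactants: 10 1-benzyl 3-tert-butyl (1R,2R,3R,4S)-2-[4-(benzyloxy)phenyl]-4-[3,4-bis(benzyloxy)phenyl]cyclobutane-1,3-dicarboxylate
Product: 12 1-benzyl 3-tert-butyl (1R,2R,3S,4S)-2-[4-(benzyloxy)phenyl]-4-[3,4-bis(benzyloxy)phenyl]cyclobutane-1,3-dicarboxylate, via potassium enolate 11 (not isolated)
Conditions: BnOK (20 mol %, from KH and BnOH), BnOH/THF (1:5), 50 °C; AcOH quench
Reagents that add atoms: none
Why: Base-mediated epimerisation through ester enolate 11 under thermodynamic control should move the tert-butoxycarbonyl group to the face opposite both aryl groups, because only the two carboxyl-bearing carbons can invert and the all-trans isomer is the energy minimum, while benzyloxide keeps the two carboxyl groups distinct (exchange at the benzyl ester is degenerate, the tert-butyl ester resists alcoholysis) and the aryl-bearing carbons are not acidic.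

Step 6
Reactants: 12 1-benzyl 3-tert-butyl (1R,2R,3S,4S)-2-[4-(benzyloxy)phenyl]-4-[3,4-bis(benzyloxy)phenyl]cyclobutane-1,3-dicarboxylate
Product: 13 (1S,2R,3R,4S)-3-[(benzyloxy)carbonyl]-2-[3,4-bis(benzyloxy)phenyl]-4-[4-(benzyloxy)phenyl]cyclobutane-1-carboxylic acid
Conditions: TFA/CH2Cl2 (1:4), 0 °C to rt
Reagents that add atoms: none
Why: Acidolysis of the tert-butyl ester by alkyl–oxygen cleavage (loss of 2-methylpropene) should free only this carboxyl group and leave the benzyl ester, the benzyl ethers and all stereocentres untouched.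

Step 7
Reactants: 14 sodium (2R)-3-(3,4-dihydroxyphenyl)-2-hydroxypropanoate (sodium (R)-danshensu)
Product: 15 benzyl (2R)-3-[3,4-bis(benzyloxy)phenyl]-2-hydroxypropanoate
Conditions: BnBr (3.3 equiv), K2CO3 (2.5 equiv), degassed DMF, argon, rt to 40 °C
Reagents that add atoms: benzyl bromide, BrCc1ccccc1
Why: Carboxylate and phenoxide O-benzylation (SN2) under carbonate, which is too weak to deprotonate the secondary alcohol or the α-C–H, should keep the R configuration.

Step 8
Reactants: 13 (1S,2R,3R,4S)-3-[(benzyloxy)carbonyl]-2-[3,4-bis(benzyloxy)phenyl]-4-[4-(benzyloxy)phenyl]cyclobutane-1-carboxylic acid; 15 benzyl (2R)-3-[3,4-bis(benzyloxy)phenyl]-2-hydroxypropanoate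
Product: 17 benzyl (2S)-3-[3,4-bis(benzyloxy)phenyl]-2-({(1S,2S,3R,4R)-3-[(benzyloxy)carbonyl]-2-[3,4-bis(benzyloxy)phenyl]-4-[4-(benzyloxy)phenyl]cyclobutane-1-carbonyl}oxy)propanoate, via alkoxyphosphonium carboxylate 16 (not isolated)
Conditions: PPh3 (1.5 equiv), DIAD (1.5 equiv), THF, 0 °C to rt
Reagents that add atoms: none
Why: In the Mitsunobu esterification the alcohol is activated as alkoxyphosphonium 16 and displaced by the carboxylate of 13 in an SN2 step with inversion, which should turn the R carbinol into the S-configured ester carbon under neutral conditions that do not touch the cyclobutane stereocentres.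

Step 9
Reactants: 17 benzyl (2S)-3-[3,4-bis(benzyloxy)phenyl]-2-({(1S,2S,3R,4R)-3-[(benzyloxy)carbonyl]-2-[3,4-bis(benzyloxy)phenyl]-4-[4-(benzyloxy)phenyl]cyclobutane-1-carbonyl}oxy)propanoate
Product: 18 (2S)-2-({(1S,2S,3R,4R)-3-carboxy-2-(3,4-dihydroxyphenyl)-4-(4-hydroxyphenyl)cyclobutane-1-carbonyl}oxy)-3-(3,4-dihydroxyphenyl)propanoic acid (CNP0270917.2)
Conditions: H2 (1 atm), Pd/C (10 wt % Pd), EtOAc/MeOH (1:1), rt; filtration and work-up under argon
Reagents that add atoms: none
Why: Catalytic hydrogenolysis should cleave the five benzyl ethers and two benzyl esters at their benzylic C–O bonds while the aliphatic ester, the cyclobutane and all stereocentres stay inert.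

**Compound list**

1 | (E)-4-hydroxycinnamic acid (p-coumaric acid) | OC(=O)/C=C/c1ccc(O)cc1 | starting material
2 | benzyl (E)-3-[4-(benzyloxy)phenyl]prop-2-enoate | O=C(OCc1ccccc1)/C=C/c1ccc(OCc2ccccc2)cc1 | intermediate
3 | 3,4-bis(benzyloxy)benzaldehyde | O=Cc1ccc(OCc2ccccc2)c(OCc2ccccc2)c1 | starting material
4 | glycine tert-butyl ester hydrochloride | Cl.NCC(=O)OC(C)(C)C | starting material
5 | tert-butyl N-[(E)-3,4-bis(benzyloxy)benzylidene]glycinate | CC(C)(C)OC(=O)C/N=C/c1ccc(OCc2ccccc2)c(OCc2ccccc2)c1 | intermediate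
6 | copper azomethine ylide (N,O-chelated copper enolate of 5; bisphosphine on copper not drawn) | CC(C)(C)OC(O[Cu])=CN=Cc1ccc(OCc2ccccc2)c(OCc2ccccc2)c1 | intermediate
7 | 4-benzyl 2-tert-butyl (2S,3S,4R,5R)-5-[3,4-bis(benzyloxy)phenyl]-3-[4-(benzyloxy)phenyl]pyrrolidine-2,4-dicarboxylate (exo adduct: 2,3-cis, 3,4-trans, 4,5-trans, 2,5-cis) | O=C(OCc1ccccc1)[C@H]([C@@H](c1ccc(OCc2ccccc2)cc1)[C@@H](C(=O)OC(C)(C)C)N3)[C@@H]3c1ccc(OCc2ccccc2)c(OCc2ccccc2)c1 | intermediate
8 | isodiazene (1,1-diazene) of 7 | O=C(OCc1ccccc1)[C@H]([C@@H](c1ccc(OCc2ccccc2)cc1)[C@@H](C(=O)OC(C)(C)C)[N+]3=[N-])[C@@H]3c1ccc(OCc2ccccc2)c(OCc2ccccc2)c1 | intermediate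
9 | 1,4-biradical (radical centres at the ester α-carbon and the benzylic carbon) | O=C(OCc1ccccc1)[C@H]([C@@H](c1ccc(OCc2ccccc2)cc1)[CH]C(=O)OC(C)(C)C)[CH]c1ccc(OCc2ccccc2)c(OCc2ccccc2)c1 | intermediate
10 | 1-benzyl 3-tert-butyl (1R,2R,3R,4S)-2-[4-(benzyloxy)phenyl]-4-[3,4-bis(benzyloxy)phenyl]cyclobutane-1,3-dicarboxylate (tert-butyl ester cis to both aryl groups) | O=C(OCc1ccccc1)[C@@H]3[C@@H](c1ccc(OCc2ccccc2)cc1)[C@@H](C(=O)OC(C)(C)C)[C@H]3c1ccc(OCc2ccccc2)c(OCc2ccccc2)c1 | intermediate
11 | potassium enolate of the tert-butyl ester of 10 | O=C(OCc1ccccc1)[C@@H]3[C@@H](c1ccc(OCc2ccccc2)cc1)C(=C([O-])OC(C)(C)C)[C@H]3c1ccc(OCc2ccccc2)c(OCc2ccccc2)c1.[K+] | intermediate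
12 | 1-benzyl 3-tert-butyl (1R,2R,3S,4S)-2-[4-(benzyloxy)phenyl]-4-[3,4-bis(benzyloxy)phenyl]cyclobutane-1,3-dicarboxylate (all-trans) | O=C(OCc1ccccc1)[C@@H]3[C@@H](c1ccc(OCc2ccccc2)cc1)[C@H](C(=O)OC(C)(C)C)[C@H]3c1ccc(OCc2ccccc2)c(OCc2ccccc2)c1 | intermediate
13 | (1S,2R,3R,4S)-3-[(benzyloxy)carbonyl]-2-[3,4-bis(benzyloxy)phenyl]-4-[4-(benzyloxy)phenyl]cyclobutane-1-carboxylic acid (all-trans) | O=C(OCc1ccccc1)[C@@H]3[C@@H](c1ccc(OCc2ccccc2)cc1)[C@H](C(=O)O)[C@H]3c1ccc(OCc2ccccc2)c(OCc2ccccc2)c1 | intermediate
14 | sodium (2R)-3-(3,4-dihydroxyphenyl)-2-hydroxypropanoate (sodium (R)-danshensu) | [Na+].[O-]C(=O)[C@H](O)Cc1ccc(O)c(O)c1 | starting material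
15 | benzyl (2R)-3-[3,4-bis(benzyloxy)phenyl]-2-hydroxypropanoate | O=C(OCc1ccccc1)[C@H](O)Cc1ccc(OCc2ccccc2)c(OCc2ccccc2)c1 | intermediate
16 | alkoxyphosphonium carboxylate (O-triphenylphosphonio derivative of 15 paired with the carboxylate of 13) | O=C(OCc1ccccc1)[C@H](O[P+](c1ccccc1)(c1ccccc1)c1ccccc1)Cc1ccc(OCc2ccccc2)c(OCc2ccccc2)c1.O=C(OCc1ccccc1)[C@@H]3[C@@H](c1ccc(OCc2ccccc2)cc1)[C@H](C(=O)[O-])[C@H]3c1ccc(OCc2ccccc2)c(OCc2ccccc2)c1 | intermediate
17 | benzyl (2S)-3-[3,4-bis(benzyloxy)phenyl]-2-({(1S,2S,3R,4R)-3-[(benzyloxy)carbonyl]-2-[3,4-bis(benzyloxy)phenyl]-4-[4-(benzyloxy)phenyl]cyclobutane-1-carbonyl}oxy)propanoate | O=C(OCc1ccccc1)[C@@H]3[C@@H](c1ccc(OCc2ccccc2)cc1)[C@H](C(=O)O[C@@H](Cc1ccc(OCc2ccccc2)c(OCc2ccccc2)c1)C(=O)OCc1ccccc1)[C@H]3c1ccc(OCc2ccccc2)c(OCc2ccccc2)c1 | intermediate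
18 | (2S)-2-({(1S,2S,3R,4R)-3-carboxy-2-(3,4-dihydroxyphenyl)-4-(4-hydroxyphenyl)cyclobutane-1-carbonyl}oxy)-3-(3,4-dihydroxyphenyl)propanoic acid (CNP0270917.2) | O=C(O)[C@@H]1[C@@H](c2ccc(O)cc2)[C@H](C(=O)O[C@@H](Cc2ccc(O)c(O)c2)C(=O)O)[C@H]1c1ccc(O)c(O)c1 | target

**Step count and risks**

Total step count: 9. Longest linear sequence: 7 steps (steps 2, 3, 4, 5, 6, 8 and 9; steps 1 and 7 prepare the two side fragments).

Steps most likely to fail:

1. Step 3. The β-aryl acrylate is a sluggish dipolarophile, and both the exo approach of the ester and the facial selection on the ylide may be incomplete, so endo adduct or low enantiomeric purity could erode the series. Fallback (enantiocontrol taken out of the cycloaddition, classical resolution): setting out from 5 and 2, the cycloaddition is run with an achiral catalyst chosen only for turnover and exo selectivity (Cu(CH3CN)4PF6, 1,2-bis(diphenylphosphino)benzene, Et3N, toluene, 40 °C). After removal of any endo isomer by chromatography this should give the racemic exo adduct, that is 7 together with its mirror image, the (2R,3R,4S,5S) pyrrolidine F1. The secondary amine is then resolved in EtOAc/EtOH with O,O′-di-p-toluoyltartaric acid of the handedness required to crystallise 7: the less soluble salt, the hydrogen di-p-toluoyltartrate of 7 F2, is recrystallised, and partition between aqueous NaHCO3 and EtOAc returns to the route at 7.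

2. Step 4. Biradical 9 may undergo β-scission into tert-butyl 4-benzyloxycinnamate and benzyl 3,4-bis(benzyloxy)cinnamate instead of closing, and the trivalent iodine reagent may attack the electron-rich benzyloxy arenes before nitrogen transfer. Fallback (stepwise N-amination and mild oxidation without hypervalent iodine): setting out from 7, N-nitrosation (tBuONO, CH2Cl2, rt) should give the N-nitroso pyrrolidine F3, and reduction with Zn in AcOH the 1-aminopyrrolidine F4. Oxidation of F4 with yellow HgO in CH2Cl2 at 0 °C generates the same isodiazene 8 at low temperature, where collapse of biradical 9 should compete better with fragmentation, and the route is rejoined at 10.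

3. Step 5. Enolisation of the shielded tert-butyl ester may be slow, which would leave the equilibration incomplete or allow ester exchange that makes the two carboxyl groups identical and thereby erases the stereochemical information of the meso-type core. Fallback (thermodynamic correction moved in front of the contraction): setting out from 7, the prolinate-type C2–H, which is flanked by nitrogen and the ester and is less shielded, is equilibrated (BnOK 10 mol %, BnOH/THF, rt) to the all-trans (2R,3S,4R,5R) pyrrolidine F5, in which the 2,3-cis strain is relieved. Contraction of F5 under the conditions of step 4, through the corresponding isodiazene F6 and the same biradical 9, should with retention place both esters trans to both aryl groups, so that the route is rejoined directly at 12.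

Further compounds

F1 | step 3 | 4-benzyl 2-tert-butyl (2R,3R,4S,5S)-5-[3,4-bis(benzyloxy)phenyl]-3-[4-(benzyloxy)phenyl]pyrrolidine-2,4-dicarboxylate (enantiomer of 7) | O=C(OCc1ccccc1)[C@@H]([C@H](c1ccc(OCc2ccccc2)cc1)[C@H](C(=O)OC(C)(C)C)N3)[C@H]3c1ccc(OCc2ccccc2)c(OCc2ccccc2)c1
F2 | step 3 | hydrogen di-p-toluoyltartrate salt of 7 (the tartrate, a single enantiomer, is drawn without stereodescriptors) | O=C(OCc1ccccc1)[C@H]([C@@H](c1ccc(OCc2ccccc2)cc1)[C@@H](C(=O)OC(C)(C)C)[NH2+]3)[C@@H]3c1ccc(OCc2ccccc2)c(OCc2ccccc2)c1.OC(=O)C(OC(=O)c1ccc(C)cc1)C(OC(=O)c1ccc(C)cc1)C(=O)[O-]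
F3 | step 4 | N-nitroso derivative of 7 | O=C(OCc1ccccc1)[C@H]([C@@H](c1ccc(OCc2ccccc2)cc1)[C@@H](C(=O)OC(C)(C)C)N3N=O)[C@@H]3c1ccc(OCc2ccccc2)c(OCc2ccccc2)c1
F4 | step 4 | 1-amino derivative of 7 | O=C(OCc1ccccc1)[C@H]([C@@H](c1ccc(OCc2ccccc2)cc1)[C@@H](C(=O)OC(C)(C)C)N3N)[C@@H]3c1ccc(OCc2ccccc2)c(OCc2ccccc2)c1
F5 | step 5 | 4-benzyl 2-tert-butyl (2R,3S,4R,5R)-5-[3,4-bis(benzyloxy)phenyl]-3-[4-(benzyloxy)phenyl]pyrrolidine-2,4-dicarboxylate (all-trans) | O=C(OCc1ccccc1)[C@H]([C@@H](c1ccc(OCc2ccccc2)cc1)[C@H](C(=O)OC(C)(C)C)N3)[C@@H]3c1ccc(OCc2ccccc2)c(OCc2ccccc2)c1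
F6 | step 5 | isodiazene (1,1-diazene) of F5 | O=C(OCc1ccccc1)[C@H]([C@@H](c1ccc(OCc2ccccc2)cc1)[C@H](C(=O)OC(C)(C)C)[N+]3=[N-])[C@@H]3c1ccc(OCc2ccccc2)c(OCc2ccccc2)c1
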